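The two carbocycles are bought as phloroglucinols, so the 2H-pyran (ring C: O1, C2, C3, C4, C4a, C8a) is the only ring that must be built. It is read as the valence tautomer of an ortho-quinone methide. Prenal condenses with a ring CH of a hexanoylphloroglucinol capped at its para oxygen, and oxa-6π closure sets C4–C4a and O1–C2 in one operation. The cap leaves two homotopic CH/OH pairs beside the acyl carbon, which places O1 next to C8. Ring B comes from enantioselective dearomative geranylation of an aminomethylated methylphloracetophenone. The aminomethyl group blocks the free carbon and then becomes the methylene bridge to C6.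

Key step: step 3

Remark on drawing: rings A (arene) and C (pyran) carry chromene numbering and ring B is the cyclohexadienone. Ring B compounds are drawn neutral and in the tautomer of the target, and CIP descriptors refer to these drawings.
The route is written for the ligand enantiomer that delivers the (4R)-centre. The sense has to be verified on the first chiral intermediate, and both enantiomers of the ligand are commercial.

Step 1
Reactants: 1 phloroglucinol (benzene-1,3,5-triol); 2 hexanoyl chloride
Product: 3 1-(2,4,6-trihydroxyphenyl)hexan-1-one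
Conditions: AlCl3 (3.5 equiv), CH2Cl2/MeNO2, 0 to 40 °C; aq HCl quench
Reagents that add atoms: none
Why: Friedel–Crafts C-acylation of the threefold symmetric triol, in which the aluminium chelate of the first aryl ketone deactivates the ring toward a second acylation.

Step 2
Reactants: 3 1-(2,4,6-trihydroxyphenyl)hexan-1-one
Product: 4 1-[2,6-dihydroxy-4-(methoxymethoxy)phenyl]hexan-1-one
Conditions: MOMCl (1.0 equiv), i-Pr2NEt (1.1 equiv), CH2Cl2, −10 to 0 °C
Reagents that add atoms: chloromethyl methyl ether (MOMCl), COCCl
Why: Williamson-type O-alkylation in which the 4-OH, para to the ketone, is the most acidic and least hindered hydroxyl and is never held in the ketone chelate, so one equivalent of the hard electrophile should cap it first and leave a mirror-symmetric ring.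

Step 3
Reactants: 4 1-[2,6-dihydroxy-4-(methoxymethoxy)phenyl]hexan-1-one; 5 3-methylbut-2-enal (prenal)
Product: 7 1-[7-hydroxy-5-(methoxymethoxy)-2,2-dimethyl-2H-chromen-8-yl]hexan-1-one, via vinyl ortho-quinone methide 6 (not isolated)
Conditions: 5 (1.1 equiv), ethylenediammonium diacetate (20 mol%), 4 Å MS, toluene, 110 °C
Reagents that add atoms: none
Why: The diammonium diacetate turns 5 into its iminium ion, one of the two homotopic ring CH carbons of 4 adds to it in a Knoevenagel-type condensation (C4–C4a), and loss of the amine dearomatises ring A to the (Z)-vinyl ortho-quinone methide 6. Compound 6 is a 1-oxatriene (O1=C8a–C4a=C4–C3=C2) that closes ring C by a thermally allowed disrotatory oxa-6π electrocyclisation, which makes O1–C2 and rearomatises ring A, so two bonds and the whole pyran arise in one operation. The closest known reaction type is the amine-catalysed formal [3+3] chromenylation of resorcinols and 4-O-alkyl acylphloroglucinols with enals. No stereocentre is formed. The step needs O1 to be the oxygen beside the acyl-bearing C8 and not the para oxygen, and the MOM cap secures this by removing the para oxygen from play and making both remaining CH/OH pairs homotopic, so that only one chromene can form. A second annulation is held back by the single equivalent of 5 and by the ketone chelate of the last free OH, and conjugate addition is blocked by the β,β-dimethyl terminus of 5.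

Step 4
Reactants: 7 1-[7-hydroxy-5-(methoxymethoxy)-2,2-dimethyl-2H-chromen-8-yl]hexan-1-one
Product: 8 1-(5,7-dihydroxy-2,2-dimethyl-2H-chromen-8-yl)hexan-1-one
Conditions: HCl (2 M in MeOH), 40 °C
Reagents that add atoms: none
Why: Acid-catalysed acetal exchange with methanol cleaves the aryl MOM ether, which is activated by the para ketone, under mild conditions that 2,2-dimethylchromenes are known to tolerate.

Step 5
Reactants: 9 2-methylbenzene-1,3,5-triol; 10 acetyl chloride
Product: 11 1-(2,4,6-trihydroxy-3-methylphenyl)ethan-1-one
Conditions: AlCl3 (3.5 equiv), CH2Cl2/MeNO2, 0 to 40 °C; aq HCl quench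
Reagents that add atoms: none
Why: Friedel–Crafts acylation at one of the two equivalent free positions of 9, with the chelated product deactivated toward a second acylation.

Step 6
Reactants: 11 1-(2,4,6-trihydroxy-3-methylphenyl)ethan-1-one; 12 formaldehyde
Product: 13 1-{3-[(dimethylamino)methyl]-2,4,6-trihydroxy-5-methylphenyl}ethan-1-one
Conditions: 37% aq CH2O (1.05 equiv), 40% aq Me2NH (1.05 equiv), EtOH, 0 °C to rt
Reagents that add atoms: dimethylamine, CNC
Why: Mannich aminomethylation can only strike the single free ring carbon of 11, and it should give a zwitterion that precipitates, blocks that carbon and already carries the future bridge carbon.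

Step 7
Reactants: 13 1-{3-[(dimethylamino)methyl]-2,4,6-trihydroxy-5-methylphenyl}ethan-1-one; 14 geranyl acetate
Product: 15 (4R)-2-acetyl-6-[(dimethylamino)methyl]-4-[(2E)-3,7-dimethylocta-2,6-dien-1-yl]-3,5-dihydroxy-4-methylcyclohexa-2,5-dien-1-one
Conditions: 14 (1.1 equiv), Pd2(dba)3·CHCl3 (2.5 mol%), trans-N,N'-bis[2-(diphenylphosphino)benzoyl]cyclohexane-1,2-diamine (7.5 mol%, enantiomer giving 15), Et3N (1.2 equiv), degassed CH2Cl2, rt
Reagents that add atoms: none
Why: Proposed new method: zerovalent palladium ionises 14 to the π-geranyl complex, and the soft ammonium phenoxide of 13 attacks its unsubstituted terminus from outside the metal through the methyl-bearing carbon, the less hindered of the two non-acylated ring carbons, so that the linear E-geranyl chain is kept, O- and N-allylation stay reversible under the catalysis, and the chiral pocket of the diphosphine should pick one enantiotopic ring face by telling the acetyl flank from the aminomethyl flank and thereby set C4; the closest known reaction types are the racemic Pd-catalysed dearomative allylation of acylphloroglucinols, the asymmetric allylic dearomatisation of naphthols, and the asymmetric prenylation and geranylation of 3-substituted oxindoles with this ligand family.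

Step 8
Reactants: 15 (4R)-2-acetyl-6-[(dimethylamino)methyl]-4-[(2E)-3,7-dimethylocta-2,6-dien-1-yl]-3,5-dihydroxy-4-methylcyclohexa-2,5-dien-1-one; 8 1-(5,7-dihydroxy-2,2-dimethyl-2H-chromen-8-yl)hexan-1-one
Product: 17 (4R)-2-acetyl-4-[(2E)-3,7-dimethylocta-2,6-dien-1-yl]-6-[(8-hexanoyl-5,7-dihydroxy-2,2-dimethyl-2H-chromen-6-yl)methyl]-3,5-dihydroxy-4-methylcyclohexa-2,5-dien-1-one, via enone methide 16 (not isolated)
Conditions: 8 (1.1 equiv), AcOH (20 mol%), 1,4-dioxane, 70 °C, N2 stream
Reagents that add atoms: none
Why: Thermal loss of dimethylamine from zwitterion 15 gives the enone methide 16, which is trapped by Friedel–Crafts-type Michael addition of C6 of 8, its only free ring carbon and one flanked by two hydroxyls (the Mannich-base route to methylene-bridged phloroglucinol dimers), while the quaternary centre is not touched.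

Compound list
1 | phloroglucinol (benzene-1,3,5-triol) | Oc1cc(O)cc(O)c1 | starting material
2 | hexanoyl chloride | CCCCCC(=O)Cl | starting material
3 | 1-(2,4,6-trihydroxyphenyl)hexan-1-one | CCCCCC(=O)c1c(O)cc(O)cc1O | intermediate
4 | 1-[2,6-dihydroxy-4-(methoxymethoxy)phenyl]hexan-1-one | CCCCCC(=O)c1c(O)cc(OCOC)cc1O | intermediate
5 | 3-methylbut-2-enal (prenal) | CC(C)=CC=O | starting material
6 | (6Z)-2-hexanoyl-3-hydroxy-5-(methoxymethoxy)-6-(3-methylbut-2-en-1-ylidene)cyclohexa-2,4-dien-1-one, formed in the flask | CCCCCC(=O)C1=C(O)C=C(OCOC)/C(=C/C=C(C)C)C1=O | intermediate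
7 | 1-[7-hydroxy-5-(methoxymethoxy)-2,2-dimethyl-2H-chromen-8-yl]hexan-1-one | CCCCCC(=O)c1c(O)cc(OCOC)c2c1OC(C)(C)C=C2 | intermediate
8 | 1-(5,7-dihydroxy-2,2-dimethyl-2H-chromen-8-yl)hexan-1-one | CCCCCC(=O)c1c(O)cc(O)c2c1OC(C)(C)C=C2 | intermediate
9 | 2-methylbenzene-1,3,5-triol | Cc1c(O)cc(O)cc1O | starting material
10 | acetyl chloride | CC(=O)Cl | starting material
11 | 1-(2,4,6-trihydroxy-3-methylphenyl)ethan-1-one | CC(=O)c1c(O)cc(O)c(C)c1O | intermediate
12 | formaldehyde | C=O | starting material
13 | 1-{3-[(dimethylamino)methyl]-2,4,6-trihydroxy-5-methylphenyl}ethan-1-one | CC(=O)c1c(O)c(CN(C)C)c(O)c(C)c1O | intermediate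
14 | geranyl acetate, (2E)-3,7-dimethylocta-2,6-dien-1-yl acetate | CC(=O)OC/C=C(\C)CCC=C(C)C | starting material
15 | (4R)-2-acetyl-6-[(dimethylamino)methyl]-4-[(2E)-3,7-dimethylocta-2,6-dien-1-yl]-3,5-dihydroxy-4-methylcyclohexa-2,5-dien-1-one | CN(C)CC1=C(O)[C@@](C)(C/C=C(\C)CCC=C(C)C)C(O)=C(C(C)=O)C1=O | intermediate
16 | 2-acetyl-4-[(2E)-3,7-dimethylocta-2,6-dien-1-yl]-3-hydroxy-4-methyl-6-methylidenecyclohex-2-ene-1,5-dione, formed in the flask, (4S) by the sequence rule with the same spatial arrangement as 15 | C=C1C(=O)[C@@](C)(C/C=C(\C)CCC=C(C)C)C(O)=C(C(C)=O)C1=O | intermediate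
17 | (4R)-2-acetyl-4-[(2E)-3,7-dimethylocta-2,6-dien-1-yl]-6-[(8-hexanoyl-5,7-dihydroxy-2,2-dimethyl-2H-chromen-6-yl)methyl]-3,5-dihydroxy-4-methylcyclohexa-2,5-dien-1-one | CCCCCC(=O)c1c(O)c(CC2=C(O)[C@@](C)(C/C=C(\C)CCC=C(C)C)C(O)=C(C(C)=O)C2=O)c(O)c2c1OC(C)(C)C=C2 | target

Total step count: 8. Longest linear sequence: 5 steps (1, 2, 3, 4, 8).

Steps most likely to fail

**Step 7 (bears the label).**
- What may go wrong: Facial selectivity may be poor, because the two flanks of the reacting carbon differ only one atom further out. Alkene geometry may partly erode through π-σ-π isomerisation of the allyl complex. Attack may leak to the aminomethyl-bearing carbon or to nitrogen.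
- Fallback: it sets out from 11 and comes back to the route at 17, using only known chemistry.
  - Compound 11 is aminomethylated (Mannich reaction) with formaldehyde and commercial (S)-N-methyl-1-phenylethylamine to 1-[2,4,6-trihydroxy-3-methyl-5-({methyl[(1S)-1-phenylethyl]amino}methyl)phenyl]ethan-1-one F1.
  - Tsuji–Trost geranylation of F1 with 14 and achiral Pd(PPh3)4 is the known racemic dearomative allylation of acylphloroglucinols. It should give the (4R,1'S)-configured geranylated Mannich base F2 together with its (4S,1'S)-epimer F3.
  - As diastereomeric zwitterions, the two are separated by fractional crystallisation or chromatography.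
  - F2 then takes the place of 15 in the union with 8, where the chiral amine leaves as the nucleofuge by way of 16 and 17 is reached.

**Step 8.**
- What may go wrong: The amine that is released may trigger retro-Michael exchange of the methylene bridge at the reaction temperature and scramble the two halves into symmetric dimers. The methide may also be consumed by self-trapping.
- Fallback: it sets out from 15 and comes back at 17.
  - Compound 15 is stirred with sodium 4-methylbenzenesulfinate in aqueous formic acid. This exchanges the amine for the sulfinate and should give the neutral, storable sulfone 2-acetyl-4-[(2E)-3,7-dimethylocta-2,6-dien-1-yl]-3,5-dihydroxy-4-methyl-6-[(4-methylbenzenesulfonyl)methyl]cyclohexa-2,5-dien-1-one F4. F4 is (4S) by the sequence rule and has the same spatial arrangement as 15.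
  - With 8 and NaHCO3 in MeCN at 0 °C to rt, F4 loses sulfinate, and 16 forms in low stationary concentration without any amine present.
  - Michael addition of C6 of 8 then gives 17 below the temperature at which the bridge exchanges.

**Step 3.**
- What may go wrong: Condensation of the acyl-deactivated, chelated ring may be sluggish. The enal may self-condense, and a second annulation at C6 may follow.
- Fallback: it sets out from 4 and comes back at 7, and it closes the same ring by a sigmatropic route instead of a condensation.
  - One of the two homotopic hydroxyls of 4 is etherified with 3-chloro-3-methylbut-1-yne (CuCl2 cat., DBU, MeCN, 0 °C) to 1-[2-hydroxy-4-(methoxymethoxy)-6-(2-methylbut-3-yn-2-yloxy)phenyl]hexan-1-one F5.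
  - Heating in xylene at 135 °C should bring about the aromatic Claisen rearrangement to the only free ortho carbon. This gives 1-[2,6-dihydroxy-4-(methoxymethoxy)-3-(3-methylbuta-1,2-dien-1-yl)phenyl]hexan-1-one F6.
  - A 1,5-hydrogen shift in F6 leads to 6, and oxa-6π closure leads to 7.

Further compounds
F1 | step 7 | 1-[2,4,6-trihydroxy-3-methyl-5-({methyl[(1S)-1-phenylethyl]amino}methyl)phenyl]ethan-1-one | C[C@@H](c1ccccc1)N(C)Cc2c(O)c(C)c(O)c(C(C)=O)c2O
F2 | step 7 | (4R)-2-acetyl-4-[(2E)-3,7-dimethylocta-2,6-dien-1-yl]-3,5-dihydroxy-4-methyl-6-({methyl[(1S)-1-phenylethyl]amino}methyl)cyclohexa-2,5-dien-1-one | C[C@@H](c1ccccc1)N(C)CC2=C(O)[C@@](C)(C/C=C(\C)CCC=C(C)C)C(O)=C(C(C)=O)C2=O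
F3 | step 7 | (4S)-2-acetyl-4-[(2E)-3,7-dimethylocta-2,6-dien-1-yl]-3,5-dihydroxy-4-methyl-6-({methyl[(1S)-1-phenylethyl]amino}methyl)cyclohexa-2,5-dien-1-one | C[C@@H](c1ccccc1)N(C)CC2=C(O)[C@](C)(C/C=C(\C)CCC=C(C)C)C(O)=C(C(C)=O)C2=O
F4 | step 8 | (4S)-2-acetyl-4-[(2E)-3,7-dimethylocta-2,6-dien-1-yl]-3,5-dihydroxy-4-methyl-6-[(4-methylbenzenesulfonyl)methyl]cyclohexa-2,5-dien-1-one | Cc1ccc(cc1)S(=O)(=O)CC2=C(O)[C@@](C)(C/C=C(\C)CCC=C(C)C)C(O)=C(C(C)=O)C2=O
F5 | step 3 | 1-[2-hydroxy-4-(methoxymethoxy)-6-(2-methylbut-3-yn-2-yloxy)phenyl]hexan-1-one | CCCCCC(=O)c1c(O)cc(OCOC)cc1OC(C)(C)C#C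
F6 | step 3 | 1-[2,6-dihydroxy-4-(methoxymethoxy)-3-(3-methylbuta-1,2-dien-1-yl)phenyl]hexan-1-one | CCCCCC(=O)c1c(O)cc(OCOC)c(C=C=C(C)C)c1O
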